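**Retrosynthetic overview**

1. The target gibberellin ⇐ its trimethyl ester ⇐ ring D by ketyl–alkyne closure (C13–C16) ⇐ ring B contracted from six to five atoms by a Wolff rearrangement, in which a ring ketone leaves the ring as the C7 carboxyl and C5 migrates to C6.
2. The six-membered-ring-B tricycle ⇐ ring A by a Diels–Alder reaction that forms C1–C10 and C4–C5 together, from a 2-silyloxydiene (C1–C4, C18, C19) and a bicyclic enone ester (rings B and C), followed by epimerisation of C5.
3. Enabling feature: in ring B, C10 carries the C20 acid and C5 is one carbon (C6) away from the C7 acid; if C7 is kept inside ring B as a ketone between C5 and C6, C5=C10 becomes the alkene of a cyclic 4-oxo-2-enoate (C7=O on C5, C20 ester on C10), a doubly activated dienophile. The same ketone later allows the C5 epimerisation (trans A/B) and the ring contraction.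
4. The enone ester ⇐ Robinson annulation of a ring C ketone with a 4-oxopentenoate (six-membered ring B), conjugate propargylation at C8, dehydrogenation to C5=C10.
5. Order of ring formation: C (bought) → B (six-membered) → A (key step) → B contracted to five → D.

Key step: step 8

Remark: gibberellane numbering (C1–C20) is used for all intermediates; β is the face of C18, H5 and H9, α the face of C19 and C20. The target is named by its substitution pattern, 3β,13-dihydroxygibberell-16-ene-7,19,20-trioic acid, and is called the target gibberellin. Centres that are later made planar (the ester-bearing carbon C10 before step 4, both centres of the aldol of step 5) are carried as mixtures and written without a stereo descriptor; the four starting materials are taken as commercial.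

Step 1
Reactants: 1 1,4-dioxaspiro[4.5]decan-7-one; 2 methyl (2E)-4-oxopent-2-enoate
Product: 3 methyl 4-oxo-2-[(8S)-7-oxo-1,4-dioxaspiro[4.5]decan-8-yl]pentanoate
Conditions: 9-amino-9-deoxy-epi-quinidine or 9-amino-9-deoxy-epi-quinine (20 mol %; whichever pseudoenantiomer leads to 8S), PhCO2H (40 mol %), PhMe, 25 °C
Reagents that add atoms: none
Why: Enamine-catalysed asymmetric Michael addition: the enamine of 1 forms on the side away from the ketal and attacks 2 at the carbon β to its ketone (α to the ester), and the chiral primary amine should set C9 by face selection.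

Step 2
Reactants: 3 Michael adduct
Product: 5 bicyclic enone ester (rings B and C), via ketol 4 (not isolated)
Conditions: pyrrolidine (30 mol %), AcOH (30 mol %), PhMe, 50 °C
Reagents that add atoms: none
Why: Intramolecular aldol condensation (second half of a Robinson annulation): the enamine of the methyl ketone (C6) adds to the ring C ketone (C8) and loss of water gives the conjugated C6=C8 enone, while the hindered ring ketone forms no enamine, so C9 should stay untouched.

Step 3
Reactants: 5 bicyclic enone ester
Product: 7 propargyl decalone, via silylalkyne ketone 6 (not isolated)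
Conditions: Me3SiC≡CCH3, n-BuLi, Me2NCH2CH2NMe2, THF, −20 °C; CuI, −40 °C; then 5, −78 to −30 °C; aq. NH4Cl; then K2CO3 (cat.), MeOH, 25 °C
Reagents that add atoms: 1-(trimethylsilyl)propyne C[Si](C)(C)C#CC
Why: Organocuprate conjugate addition to the β,β-disubstituted enone creates the quaternary C8 by axial attack on ring B, which should give the cis-fused decalin (C8–C15 bond cis to H9); the terminal silyl group disfavours the allenyl form of the copper reagent and is then removed by methanolysis.

Step 4
Reactants: 7 propargyl decalone
Product: 8 enone ester dienophile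
Conditions: IBX, DMSO/PhF, 70 °C
Reagents that add atoms: none
Why: IBX α,β-dehydrogenation of a ketone: C8 is quaternary, so only C5–C10 can be desaturated, which gives the cyclic 4-oxo-2-enoate and removes the undefined C10 centre.

Step 5
Reactants: 9 methyl propanoate; 10 acrolein
Product: 11 methyl 3-hydroxy-2-methylpent-4-enoate
Conditions: LiN(i-Pr)2, THF, −78 °C; then 10; AcOH quench
Reagents that add atoms: none
Why: Aldol addition of the lithium ester enolate to the aldehyde carbon of acrolein (1,2-addition at low temperature); both new stereocentres are removed in steps 6 and 7, so the mixture is used as such.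

Step 6
Reactants: 11 aldol
Product: 12 methyl 2-methyl-3-oxopent-4-enoate
Conditions: Dess–Martin periodinane, CH2Cl2, 0 °C
Reagents that add atoms: none
Why: Dess–Martin oxidation of the allylic alcohol to the vinyl ketone under non-basic conditions, which should spare the polymerisable β-keto ester; it is carried on cold and unpurified.

Step 7
Reactants: 12 keto ester
Product: 13 methyl (2Z)-2-methyl-3-[(triisopropylsilyl)oxy]penta-2,4-dienoate
Conditions: NaN(SiMe3)2, THF, −78 °C; then i-Pr3SiOTf
Reagents that add atoms: triisopropylsilyl trifluoromethanesulfonate CC(C)[Si](OS(=O)(=O)C(F)(F)F)(C(C)C)C(C)C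
Why: Silyl enol ether formation by O-silylation of the chelated sodium enolate of the β-keto ester, which should give the Z dienol ether with the silyloxy group cis to the ester.

Step 8
Reactants: 8 enone ester dienophile; 13 silyloxydiene
Product: 14 cis-fused cycloadduct (rings A, B, C)
Conditions: PhMe, 2,6-di-tert-butyl-4-methylphenol (cat.), 120 °C, sealed tube
Reagents that add atoms: none
Why: Thermal normal-demand Diels–Alder reaction: diene 13 adds across C5=C10 of 8 in one suprafacial [4+2] event that forms C4–C5 and C1–C10 and leaves the C2=C3 silyl enol ether; the closest known type is the cycloaddition of 2-silyloxydienes with 3-alkoxycarbonylcyclohex-2-enones and other cyclic 4-oxo-2-enoates. Ring A is the only ring closed, as the six-membered ring of an intermolecular [4+2] cycloaddition. C10: the diene should add to the convex face of the cis-fused bicycle, anti to the C9–C11 bond of ring C and on the side of H9, which places C1 β and the C20 ester α. C4: the Z geometry of 13 puts its ester on the outside of the diene, and the transition state with the C20 ester endo and the bulky bicycle exo then places C19 cis to C20 (α) and C18 β; C5 arises from cis addition with H5 α, which step 9 corrects. Regioselectivity is needed and should be secured by substitution: each partner has one fully substituted and one unhindered terminus (C4 and C1 of the diene, C10 and C5 of the dienophile), so only the C1–C10/C4–C5 pairing avoids a bond between two fully substituted carbons, while the opposed silyloxy and ester groups leave the diene electronically almost unbiased.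

Step 9
Reactants: 14 cis-fused cycloadduct
Product: 15 trans-fused tricyclic ketone
Conditions: 1,8-diazabicyclo[5.4.0]undec-7-ene (DBU), PhMe, 60 °C
Reagents that add atoms: none
Why: Base-mediated epimerisation α to the C7 ketone: reversible enolisation toward C5 and reprotonation on the β face, which is open whereas the α face is screened by the axial C19 and C20 esters, should funnel the cis adduct into the trans-fused decalone (H5 β, anti to the C20 ester).

Step 10
Reactants: 15 trans-fused tricyclic ketone
Product: 17 diazoketone, via trifluoroacetyl ketone 16 (not isolated)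
Conditions: LiN(SiMe3)2, THF, −78 °C; CF3CO2CH2CF3; then 4-acetamidobenzenesulfonyl azide, Et3N, MeCN, 25 °C
Reagents that add atoms: 4-acetamidobenzenesulfonyl azide CC(=O)Nc1ccc(cc1)S(=O)(=O)N=[N+]=[N-]; 2,2,2-trifluoroethyl trifluoroacetate O=C(OCC(F)(F)F)C(F)(F)F (its acyl group is found only in 16)
Why: Deacylative (Regitz-type) diazo transfer: kinetic deprotonation at the C6 methylene (C5 is a hindered methine) and trifluoroacetylation activate C6, and the sulfonyl azide then delivers N2 with loss of the trifluoroacetyl group.

Step 11
Reactants: 17 diazoketone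
Product: 20 ring-contracted triester, via ketene 18 (not isolated), via 6-epi ester 19 (not isolated)
Conditions: hν (medium-pressure mercury lamp, Pyrex filter), MeOH, 20 °C; then NaOMe (cat.), MeOH, 40 °C
Reagents that add atoms: methanol CO
Why: Photochemical Wolff rearrangement with ring contraction: loss of N2 lets C5 migrate from C7 to C6 with retention, methanol traps the ketene as the C7 methyl ester, and methoxide should equilibrate C6 from the kinetic 6α-ester (protonation on the open β face) to the more stable 6β-ester trans to C4.

Step 12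
Reactants: 20 ring-contracted triester
Product: 21 3-ketone
Conditions: Bu4NF, AcOH, THF, 0 °C
Reagents that add atoms: none
Why: Fluoride-induced cleavage of the silyl enol ether with buffered protonation at C2 unveils the C3 ketone of a β-keto ester that cannot enolise toward the quaternary C4.

Step 13
Reactants: 21 3-ketone
Product: 22 3β-alcohol
Conditions: LiBH(s-Bu)3, THF, −78 °C
Reagents that add atoms: none
Why: Diastereoselective ketone reduction with a bulky trialkylborohydride: equatorial delivery of hydride, away from the β-axial hydrogens at C1 and C5, should give the axial 3β-alcohol cis to C18.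

Step 14
Reactants: 22 3β-alcohol
Product: 23 13-ketone
Conditions: pyridinium p-toluenesulfonate (cat.), acetone/H2O, 55 °C
Reagents that add atoms: water O
Why: Acid-catalysed hydrolysis of the dioxolane ketal frees the ring C ketone under conditions that the β-hydroxy ester and the alkyne should tolerate.

Step 15
Reactants: 23 13-ketone
Product: 24 trimethyl ester of the target gibberellin
Conditions: SmI2, (Me2N)3PO, t-BuOH, THF, 0 to 25 °C
Reagents that add atoms: none
Why: Samarium-diiodide-mediated ketyl–alkyne reductive cyclisation: the C13 ketyl adds 5-exo-dig to C16, the vinyl radical is reduced and protonated to the exocyclic methylene, and the bridge can only close cis across ring C, which fixes C13.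

Step 16
Reactants: 24 trimethyl ester of the target gibberellin
Product: 25 target gibberellin (3β,13-dihydroxygibberell-16-ene-7,19,20-trioic acid)
Conditions: LiS(n-Pr), (Me2N)3PO, 25 °C; then aq. HCl to pH 3
Reagents that add atoms: none
Why: SN2 demethylation of the three methyl esters by thiolate (attack at the methyl carbon, insensitive to the hindrance at the C19 and C20 acyl carbons) avoids hydrolysis conditions that could cause retro-aldol cleavage at C3–C4 or rearrangement of the tertiary allylic alcohol.

**Compound list**

1 | 1,4-dioxaspiro[4.5]decan-7-one (ring C; ketone carbon = C8, ketal carbon = C13) | O=C1CCCC2(C1)OCCO2 | starting material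
2 | methyl (2E)-4-oxopent-2-enoate (gives C6, C7, C5, C10, C20) | CC(=O)/C=C/C(=O)OC | starting material
3 | methyl 4-oxo-2-[(8S)-7-oxo-1,4-dioxaspiro[4.5]decan-8-yl]pentanoate (C9 set, C10 epimers) | O=C1CC2(OCCO2)CC[C@H]1C(C(=O)OC)CC(C)=O | intermediate
4 | bicyclic ketol: 8-hydroxy-7-ketone of rings B and C, 13,13-ethylenedioxy, 10-CO2Me (not isolated) | O=C1CC2(O)CC3(OCCO3)CC[C@H]2C(C(=O)OC)C1 | intermediate
5 | bicyclic enone ester: ring B cyclohexenone [C7(=O), C6=C8] fused to ring C (13,13-ethylenedioxy), 9β-H, 10-CO2Me (C10 epimers) | O=C1C=C2CC3(OCCO3)CC[C@H]2C(C(=O)OC)C1 | intermediate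
6 | cis-fused 7-ketone with 8β-[3-(trimethylsilyl)prop-2-yn-1-yl], 9β-H (not isolated) | C[Si](C)(C)C#CC[C@]23CC4(OCCO4)CC[C@H]2C(C(=O)OC)CC(=O)C3 | intermediate
7 | cis-fused 7-ketone with 8β-propargyl, 9β-H, 10-CO2Me (C10 epimers), 13,13-ethylenedioxy | C#CC[C@]23CC4(OCCO4)CC[C@H]2C(C(=O)OC)CC(=O)C3 | intermediate
8 | enone ester dienophile: cis-fused bicycle, ring B a 4-oxo-2-enoate [C20 ester on C10, C5=C10, C7(=O)], 8β-propargyl, 9β-H, 13,13-ethylenedioxy | C#CC[C@]23CC4(OCCO4)CC[C@H]2C(C(=O)OC)=CC(=O)C3 | intermediate
9 | methyl propanoate (gives C18, C4, C19) | CCC(=O)OC | starting material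
10 | acrolein (gives C3, C2, C1) | C=CC=O | starting material
11 | methyl 3-hydroxy-2-methylpent-4-enoate (diastereomer mixture) | C=CC(O)C(C)C(=O)OC | intermediate
12 | methyl 2-methyl-3-oxopent-4-enoate (racemic, enolisable) | C=CC(=O)C(C)C(=O)OC | intermediate
13 | methyl (2Z)-2-methyl-3-[(triisopropylsilyl)oxy]penta-2,4-dienoate | C=C/C(O[Si](C(C)C)(C(C)C)C(C)C)=C(\C)C(=O)OC | intermediate
14 | cis-fused cycloadduct: ring A with C2=C3 silyl enol ether, 4β-methyl, 4α-CO2Me, 10α-CO2Me, 5α-H; six-membered ring B with C7 ketone; 8β-propargyl; 13,13-ethylenedioxy | C#CC[C@]23CC4(OCCO4)CC[C@H]2[C@]1(C(=O)OC)CC=C(O[Si](C(C)C)(C(C)C)C(C)C)[C@@](C)(C(=O)OC)[C@@H]1C(=O)C3 | intermediate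
15 | trans-fused tricyclic ketone (5β-H epimer of 14) | C#CC[C@]23CC4(OCCO4)CC[C@H]2[C@]1(C(=O)OC)CC=C(O[Si](C(C)C)(C(C)C)C(C)C)[C@@](C)(C(=O)OC)[C@H]1C(=O)C3 | intermediate
16 | 6-trifluoroacetyl derivative of 15 (enolising 1,3-dicarbonyl, C6 not configurationally defined; not isolated) | C#CC[C@]23CC4(OCCO4)CC[C@H]2[C@]1(C(=O)OC)CC=C(O[Si](C(C)C)(C(C)C)C(C)C)[C@@](C)(C(=O)OC)[C@H]1C(=O)C3C(=O)C(F)(F)F | intermediate
17 | 6-diazo-7-ketone | C#CC[C@]23CC4(OCCO4)CC[C@H]2[C@]1(C(=O)OC)CC=C(O[Si](C(C)C)(C(C)C)C(C)C)[C@@](C)(C(=O)OC)[C@H]1C(=O)C3=[N+]=[N-] | intermediate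
18 | ring-contracted ketene (C6=C7=O, ring B five-membered; not isolated) | C#CC[C@]23CC4(OCCO4)CC[C@H]2[C@]1(C(=O)OC)CC=C(O[Si](C(C)C)(C(C)C)C(C)C)[C@@](C)(C(=O)OC)[C@H]1C3=C=O | intermediate
19 | 6α-methoxycarbonyl epimer (6-epi ester; not isolated) | C#CC[C@]23CC4(OCCO4)CC[C@H]2[C@]1(C(=O)OC)CC=C(O[Si](C(C)C)(C(C)C)C(C)C)[C@@](C)(C(=O)OC)[C@H]1[C@H]3C(=O)OC | intermediate
20 | ring-contracted triester: 6β-CO2Me (C7), 4α-CO2Me (C19), 10α-CO2Me (C20), C2=C3 silyl enol ether, 8-propargyl, 13,13-ethylenedioxy | C#CC[C@]23CC4(OCCO4)CC[C@H]2[C@]1(C(=O)OC)CC=C(O[Si](C(C)C)(C(C)C)C(C)C)[C@@](C)(C(=O)OC)[C@H]1[C@@H]3C(=O)OC | intermediate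
21 | 3-ketone triester (13,13-ethylenedioxy, 8-propargyl) | C#CC[C@]23CC4(OCCO4)CC[C@H]2[C@]1(C(=O)OC)CCC(=O)[C@@](C)(C(=O)OC)[C@H]1[C@@H]3C(=O)OC | intermediate
22 | 3β-hydroxy triester (13,13-ethylenedioxy, 8-propargyl) | C#CC[C@]23CC4(OCCO4)CC[C@H]2[C@]1(C(=O)OC)CC[C@H](O)[C@@](C)(C(=O)OC)[C@H]1[C@@H]3C(=O)OC | intermediate
23 | 3β-hydroxy-13-ketone triester with 8-propargyl | C#CC[C@]23CC(=O)CC[C@H]2[C@]1(C(=O)OC)CC[C@H](O)[C@@](C)(C(=O)OC)[C@H]1[C@@H]3C(=O)OC | intermediate
24 | trimethyl ester of the target gibberellin (trimethyl 3β,13-dihydroxygibberell-16-ene-7,19,20-trioate) | C=C1C[C@]23C[C@@]1(O)CC[C@H]2[C@]1(C(=O)OC)CC[C@H](O)[C@@](C)(C(=O)OC)[C@H]1[C@@H]3C(=O)OC | intermediate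
25 | target gibberellin: 3β,13-dihydroxygibberell-16-ene-7,19,20-trioic acid (4α-CO2H, 10α-CO2H, 6β-CO2H, 5β-H, 9β-H) | C=C1C[C@]23C[C@@]1(O)CC[C@H]2[C@]1(C(=O)O)CC[C@H](O)[C@@](C)(C(=O)O)[C@H]1[C@@H]3C(=O)O | target

**Totals and risks**

Total step count: 16. Longest linear sequence: 13 steps (steps 1–4 and 8–16).

Risk 1, step 8 (cycloaddition): the union may be too slow, because the diene terminus C4 is fully substituted (inside methyl group) and C10 of the dienophile becomes quaternary; at the temperature then needed, the endo and facial preferences may erode. Fallback (anionic double Michael annulation in place of the concerted cycloaddition): it sets out from 8 and keto ester 12. The sodium enolate of 12 (NaH, THF, −20 °C) is added to 8; conjugate addition of C4 to C5 is followed by ring closure of the C10 ester enolate onto the vinyl ketone terminus C1. The resulting C2–C3 sodium enolate F1 is silylated in the same flask with i-Pr3SiOTf, which comes back to the route at 14.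

Risk 2, step 9 (C5 epimerisation): the equilibrium may stop short of full conversion, since in the trans isomer the equatorial C18 methyl group lies close to the C7 carbonyl oxygen. Fallback (kinetic protonation instead of equilibration): from 14, silylation under equilibrating conditions (Me3SiOTf, Et3N, CH2Cl2, 0 to 25 °C) should give the more substituted C5=C7 trimethylsilyl enol ether F2. Protodesilylation at −78 °C (Bu4NF, AcOH, THF) delivers the proton to C5 from the open β face and comes back to the route at 15.

Risk 3, step 3 (conjugate propargylation): the copper reagent may transfer its allenyl form or fail to add to the hindered ring-fusion carbon. Fallback (allyl transfer and later conversion into the alkyne): from 5, allylmagnesium bromide with CuBr·SMe2 and Me3SiCl (THF, −78 °C) should give the cis-fused allyl ketone F3. Ozonolysis (O3, CH2Cl2, −78 °C; Me2S) gives aldehyde F4, and Seyferth–Gilbert homologation with dimethyl (1-diazo-2-oxopropyl)phosphonate (K2CO3, MeOH, 25 °C) turns the aldehyde into the terminal alkyne and comes back to the route at 7.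

Further compounds
F1 | step 8 | sodium C2–C3 enolate of the cis-fused annulated 3-ketone | C#CC[C@]23CC4(OCCO4)CC[C@H]2[C@]1(C(=O)OC)CC=C([O-])[C@@](C)(C(=O)OC)[C@@H]1C(=O)C3.[Na+]
F2 | step 9 | C5=C7 trimethylsilyl enol ether of 14 | C#CC[C@]23CC4(OCCO4)CC[C@H]2[C@]1(C(=O)OC)CC=C(O[Si](C(C)C)(C(C)C)C(C)C)[C@@](C)(C(=O)OC)C1=C(O[Si](C)(C)C)C3
F3 | step 3 | cis-fused 8β-allyl 7-ketone (C10 epimers) | C=CC[C@]23CC4(OCCO4)CC[C@H]2C(C(=O)OC)CC(=O)C3
F4 | step 3 | cis-fused 8β-(2-oxoethyl) 7-ketone (C10 epimers) | O=CC[C@]23CC4(OCCO4)CC[C@H]2C(C(=O)OC)CC(=O)C3
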